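**Retrosynthetic overview**

1. Target 22 ⇒ (lactone opening by MeOH) tricyclic lactone 21 ⇒ prenylated chromanone 18 + hex-2-ynal 20. One chiral-carbene operation makes the aryl C8–C3' bond, sets the R centre and brings in the ester carbon at the right oxidation level.
2. Enabling feature: in ring A (the phloroglucinol ring) O7–H/C8–H is a free enol unit of a vinylogous acid (HO–C7=C8, conjugated through C8a=C4a to C4=O). O5–H is tied to C4=O by a hydrogen bond and C6 is blocked by prenyl, so O7 takes the acyl unit and C8 is the only carbon that can receive its β-carbon, through a temporary six-membered lactone (ring C).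
3. 18 ⇒ 6-allyl compound 16 (cross-metathesis) ⇒ 5-O-allyl ether 14 (Claisen shift O5→C6, O7 masked as acetate) ⇒ chromanone 12.
4. 12 ⇒ Mitsunobu closure of ring B (O1–C2 bond, inversion) of syn-aldol ketone 11 ⇒ aryllithium 9 (from tris-MOM phloroglucinol) + Weinreb amide 6 (Evans syn-aldol).
5. Ring order: ring A bought as phloroglucinol → ring B (step 7) → temporary ring C (step 14, formed and opened in one pot).

Key step: step 14

Assumption: the (5aS,10bR) triazolium precatalyst of step 14 is taken to shield the Si face of C3' of the bound (E)-hex-2-enoyl azolium; should the sense be the opposite, the equally available (5aR,10bS) antipode is used with no other change.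

**Route**

Step 1
Reactants: 1 (S)-4-benzyl-3-propanoyl-1,3-oxazolidin-2-one; 2 acetaldehyde
Product: 4 (S)-4-benzyl-3-[(2S,3R)-3-hydroxy-2-methylbutanoyl]-1,3-oxazolidin-2-one, via dibutylboron Z-enolate 3 (not isolated)
Conditions: Bu2BOTf, iPr2NEt, CH2Cl2, 0 °C; then 2, −78 → 0 °C; pH 7 buffer, MeOH, H2O2, 0 °C
Reagents that add atoms: none
Why: Evans syn-aldol reaction, in which the Z-boron enolate reacts through a closed Zimmerman–Traxler chair and the benzyl group of the auxiliary shields one enolate face, so both new centres (2S,3R, syn) are set by auxiliary control.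

Step 2
Reactants: 4 (S)-4-benzyl-3-[(2S,3R)-3-hydroxy-2-methylbutanoyl]-1,3-oxazolidin-2-one
Product: 5 (2S,3R)-3-hydroxy-N-methoxy-N,2-dimethylbutanamide
Conditions: MeNHOMe·HCl, AlMe3, THF, −20 → 0 °C; aq. Rochelle salt
Reagents that add atoms: N,O-dimethylhydroxylamine hydrochloride, CNOC.Cl
Why: AlMe3-mediated transamination of the imide to the Weinreb amide is assisted by the free β-hydroxyl through an aluminium chelate and should leave both stereocentres untouched.

Step 3
Reactants: 5 (2S,3R)-3-hydroxy-N-methoxy-N,2-dimethylbutanamide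
Product: 6 (2S,3R)-3-[(tert-butyldimethylsilyl)oxy]-N-methoxy-N,2-dimethylbutanamide
Conditions: TBSOTf, 2,6-lutidine, CH2Cl2, −78 → 0 °C
Reagents that add atoms: tert-butyldimethylsilyl trifluoromethanesulfonate, CC(C)(C)[Si](C)(C)OS(=O)(=O)C(F)(F)F
Why: Standard silylation of a secondary alcohol, which removes the acidic proton and the retro-aldol pathway before the organolithium step.

Step 4
Reactants: 7 phloroglucinol (benzene-1,3,5-triol)
Product: 8 1,3,5-tris(methoxymethoxy)benzene
Conditions: NaH, MOMCl, DMF, 0 °C → rt
Reagents that add atoms: chloromethyl methyl ether, COCCl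
Why: Williamson-type O-alkylation of the triphenoxide gives the threefold-symmetric tris-MOM ether, in which all three ring C–H positions are equivalent and doubly activated for lithiation.

Step 5
Reactants: 8 1,3,5-tris(methoxymethoxy)benzene; 6 (2S,3R)-3-[(tert-butyldimethylsilyl)oxy]-N-methoxy-N,2-dimethylbutanamide
Product: 10 (2S,3R)-3-[(tert-butyldimethylsilyl)oxy]-2-methyl-1-[2,4,6-tris(methoxymethoxy)phenyl]butan-1-one, via aryllithium 9 (not isolated)
Conditions: n-BuLi, THF, 0 °C, 1 h; then 6, −78 → 0 °C; aq. NH4Cl
Reagents that add atoms: none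
Why: Directed ortho-lithiation between two MOM ethers followed by Weinreb ketone synthesis, where the chelated tetrahedral intermediate should prevent over-addition and α-epimerisation.

Step 6
Reactants: 10 (2S,3R)-3-[(tert-butyldimethylsilyl)oxy]-2-methyl-1-[2,4,6-tris(methoxymethoxy)phenyl]butan-1-one
Product: 11 (2S,3R)-3-hydroxy-2-methyl-1-(2,4,6-trihydroxyphenyl)butan-1-one
Conditions: 3 M HCl, MeOH, 40 °C
Reagents that add atoms: none
Why: Acid-catalysed acetal exchange removes the three MOM groups and the silyl ether in one operation, and the ketone, deactivated by conjugation and hydrogen bonding to the ortho phenols, should resist dehydration under these mild conditions.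

Step 7
Reactants: 11 (2S,3R)-3-hydroxy-2-methyl-1-(2,4,6-trihydroxyphenyl)butan-1-one
Product: 12 (2S,3S)-5,7-dihydroxy-2,3-dimethylchroman-4-one (trans)
Conditions: PPh3, DIAD, THF (0.01 M), 0 °C → rt
Reagents that add atoms: none
Why: Intramolecular Mitsunobu etherification (6-exo-tet) in which an ortho phenol displaces the activated carbinol with inversion, turning the 3R carbinol of the syn aldol into the 2S ether carbon of the trans-2,3-dimethylchromanone; the two ortho hydroxyls are equivalent, so no regiochemical question arises.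

Step 8
Reactants: 12 (2S,3S)-5,7-dihydroxy-2,3-dimethylchroman-4-one
Product: 13 (2S,3S)-5-hydroxy-2,3-dimethyl-4-oxochroman-7-yl acetate
Conditions: Ac2O (1.05 equiv), pyridine, CH2Cl2, 0 °C
Reagents that add atoms: acetic anhydride, CC(=O)OC(C)=O
Why: Selective O-acylation, since O5–H is deactivated by its hydrogen bond to C4=O and only O7–H should react.

Step 9
Reactants: 13 (2S,3S)-5-hydroxy-2,3-dimethyl-4-oxochroman-7-yl acetate
Product: 14 (2S,3S)-5-(allyloxy)-2,3-dimethyl-4-oxochroman-7-yl acetate
Conditions: allyl alcohol, PPh3, DIAD, THF, 0 °C → rt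
Reagents that add atoms: prop-2-en-1-ol, C=CCO
Why: Mitsunobu O-alkylation of the chelated phenol with a primary allylic alcohol proceeds without a base that could epimerise C3 or cleave the acetate.

Step 10
Reactants: 14 (2S,3S)-5-(allyloxy)-2,3-dimethyl-4-oxochroman-7-yl acetate
Product: 16 (2S,3S)-6-allyl-5-hydroxy-2,3-dimethyl-4-oxochroman-7-yl acetate, via ortho-dienone 15 (not isolated)
Conditions: 1,2-dichlorobenzene, 190 °C, sealed tube
Reagents that add atoms: none
Why: Aromatic Claisen rearrangement delivers the allyl group from O5 to C6, the only ortho carbon that bears hydrogen, and tautomerisation of the dienone restores the phenol, so C8 stays free.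

Step 11
Reactants: 16 (2S,3S)-6-allyl-5-hydroxy-2,3-dimethyl-4-oxochroman-7-yl acetate
Product: 17 (2S,3S)-5-hydroxy-2,3-dimethyl-6-(3-methylbut-2-en-1-yl)-4-oxochroman-7-yl acetate
Conditions: second-generation Grubbs catalyst (H2IMes)(PCy3)Cl2Ru=CHPh (5 mol %), 2-methylbut-2-ene (excess), CH2Cl2, 40 °C
Reagents that add atoms: 2-methylbut-2-ene, CC=C(C)C
Why: Olefin cross-metathesis of the terminal allyl group with excess 2-methylbut-2-ene converts allyl into prenyl with loss of propene, while the aryl acetate and the chelated phenol are spectators.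

Step 12
Reactants: 17 (2S,3S)-5-hydroxy-2,3-dimethyl-6-(3-methylbut-2-en-1-yl)-4-oxochroman-7-yl acetate
Product: 18 (2S,3S)-5,7-dihydroxy-2,3-dimethyl-6-(3-methylbut-2-en-1-yl)chroman-4-one
Conditions: K2CO3 (0.2 equiv), MeOH, 0 °C; pH 7 buffer
Reagents that add atoms: none
Why: Base-catalysed methanolysis of the activated aryl acetate at low temperature frees O7–H and should be too mild to epimerise C3.

Step 13
Reactants: 19 hex-2-yn-1-ol
Product: 20 hex-2-ynal
Conditions: MnO2 (activated, excess), CH2Cl2, rt; filtered solution used directly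
Reagents that add atoms: none
Why: MnO2 oxidises propargylic alcohols selectively to ynals without over-oxidation, and filtration gives a solution of the volatile aldehyde ready for use.

Step 14
Reactants: 18 (2S,3S)-5,7-dihydroxy-2,3-dimethyl-6-(3-methylbut-2-en-1-yl)chroman-4-one; 20 hex-2-ynal
Product: 22 methyl (3R)-3-[(2S,3S)-5,7-dihydroxy-2,3-dimethyl-6-(3-methylbut-2-en-1-yl)-4-oxochroman-8-yl]hexanoate, via tricyclic lactone 21 (not isolated)
Conditions: (5aS,10bR)-2-mesityl-5a,10b-dihydro-4H,6H-indeno[2,1-b][1,2,4]triazolo[4,3-d][1,4]oxazin-2-ium chloride (10 mol %), toluene, 40 °C, no added base; then MeOH (excess), Et3N (0.2 equiv), rt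
Reagents that add atoms: methanol, CO
Why: The carbene adds to ynal 20 and the Breslow intermediate isomerises by internal redox to the (E)-hex-2-enoyl azolium; O7 of 18 adds to its acyl carbon and the hemiacetal undergoes a [3,3] (Coates–Claisen) shift that forms the C8–C3' bond, after which the rearomatised O7 acylates intramolecularly to close lactone 21 and release the carbene. The closest known reaction type is the chiral-triazolium-catalysed annulation of ynals with kojic acids and naphthols to dihydropyranones, followed by ring opening with MeOH. The lactone ring closes by 6-exo-trig addition–elimination of O7 at the acyl azolium carbon and is opened in the same pot by methanolysis of this activated aryl ester, which leaves the methyl ester and the free O7–H of 22. The new centre is set by catalyst control: the indane of the triazolium shields one face of the s-cis acyl azolium so that C8 bonds to the Re face of C3', giving R, and the remote C2 and C3 centres should have little influence. The step needs O7/C8 selectivity over O5/C6 and no erosion at C3: O5–H is hydrogen-bonded to C4=O, C6 carries prenyl so a shift there cannot rearomatise, and the absence of added base during the carbene stage protects the α-stereocentre.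

**Compound list**

1 | (S)-4-benzyl-3-propanoyl-1,3-oxazolidin-2-one | CCC(=O)N1[C@@H](Cc2ccccc2)COC1=O | starting material
2 | acetaldehyde | CC=O | starting material
3 | dibutylboron (Z)-enolate of 1 | C/C=C(/N1[C@@H](Cc2ccccc2)COC1=O)OB(CCCC)CCCC | intermediate
4 | (S)-4-benzyl-3-[(2S,3R)-3-hydroxy-2-methylbutanoyl]-1,3-oxazolidin-2-one | C[C@@H](O)[C@H](C)C(=O)N1[C@@H](Cc2ccccc2)COC1=O | intermediate
5 | (2S,3R)-3-hydroxy-N-methoxy-N,2-dimethylbutanamide | C[C@@H](O)[C@H](C)C(=O)N(C)OC | intermediate
6 | (2S,3R)-3-[(tert-butyldimethylsilyl)oxy]-N-methoxy-N,2-dimethylbutanamide | C[C@@H](O[Si](C)(C)C(C)(C)C)[C@H](C)C(=O)N(C)OC | intermediate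
7 | phloroglucinol (benzene-1,3,5-triol) | Oc1cc(O)cc(O)c1 | starting material
8 | 1,3,5-tris(methoxymethoxy)benzene | COCOc1cc(OCOC)cc(OCOC)c1 | intermediate
9 | 2,4,6-tris(methoxymethoxy)phenyllithium | [Li]c1c(OCOC)cc(OCOC)cc1OCOC | intermediate
10 | (2S,3R)-3-[(tert-butyldimethylsilyl)oxy]-2-methyl-1-[2,4,6-tris(methoxymethoxy)phenyl]butan-1-one | C[C@@H](O[Si](C)(C)C(C)(C)C)[C@H](C)C(=O)c1c(OCOC)cc(OCOC)cc1OCOC | intermediate
11 | (2S,3R)-3-hydroxy-2-methyl-1-(2,4,6-trihydroxyphenyl)butan-1-one | C[C@@H](O)[C@H](C)C(=O)c1c(O)cc(O)cc1O | intermediate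
12 | (2S,3S)-5,7-dihydroxy-2,3-dimethylchroman-4-one (trans) | Oc1cc(O)c2c(c1)O[C@@H](C)[C@H](C)C2=O | intermediate
13 | (2S,3S)-5-hydroxy-2,3-dimethyl-4-oxochroman-7-yl acetate | CC(=O)Oc1cc(O)c2c(c1)O[C@@H](C)[C@H](C)C2=O | intermediate
14 | (2S,3S)-5-(allyloxy)-2,3-dimethyl-4-oxochroman-7-yl acetate | CC(=O)Oc1cc(OCC=C)c2c(c1)O[C@@H](C)[C@H](C)C2=O | intermediate
15 | ortho-dienone: (2S,3S)-6-allyl-2,3-dimethyl-4,5-dioxo-3,4,5,6-tetrahydro-2H-chromen-7-yl acetate (both C6 epimers) | CC(=O)OC1=CC2=C(C(=O)C1CC=C)C(=O)[C@@H](C)[C@H](C)O2 | intermediate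
16 | (2S,3S)-6-allyl-5-hydroxy-2,3-dimethyl-4-oxochroman-7-yl acetate | CC(=O)Oc1c(CC=C)c(O)c2c(c1)O[C@@H](C)[C@H](C)C2=O | intermediate
17 | (2S,3S)-5-hydroxy-2,3-dimethyl-6-(3-methylbut-2-en-1-yl)-4-oxochroman-7-yl acetate | CC(=O)Oc1c(CC=C(C)C)c(O)c2c(c1)O[C@@H](C)[C@H](C)C2=O | intermediate
18 | (2S,3S)-5,7-dihydroxy-2,3-dimethyl-6-(3-methylbut-2-en-1-yl)chroman-4-one | Oc1c(CC=C(C)C)c(O)c2c(c1)O[C@@H](C)[C@H](C)C2=O | intermediate
19 | hex-2-yn-1-ol | CCCC#CCO | starting material
20 | hex-2-ynal | CCCC#CC=O | intermediate
21 | tricyclic lactone: (R)-4-propyl-3,4-dihydro-2-pyranone ring fused through O7 and C8 onto chromanone 18 (5-OH, 6-prenyl, 2S,3S retained) | CCC[C@H](CC(=O)O1)c2c1c(CC=C(C)C)c(O)c1c2O[C@@H](C)[C@H](C)C1=O | intermediate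
22 | methyl (3R)-3-[(2S,3S)-5,7-dihydroxy-2,3-dimethyl-6-(3-methylbut-2-en-1-yl)-4-oxochroman-8-yl]hexanoate | CCC[C@H](CC(=O)OC)c1c(O)c(CC=C(C)C)c(O)c2c1O[C@@H](C)[C@H](C)C2=O | target

**Step count and risks**

Total step count: 14. Longest linear sequence: 12 steps (1, 2, 3, 5, 6, 7, 8, 9, 10, 11, 12, 14).

Steps most likely to fail:

Step 14. The acyl azolium may only acylate O7 (redox esterification without the carbon–carbon shift), or the facial selectivity at C3' may be poor. The fallback changes the activation mode to iminium catalysis and sets out from 18. Friedel–Crafts alkylation of C8 with commercial (E)-hex-2-enal under a diphenylprolinol trimethylsilyl ether catalyst (enantiomer chosen for Re-face attack, PhCO2H co-catalyst, toluene, rt), followed by hemiacetalisation onto O7, should give the C8-alkylated lactol F1. Oxidation of the lactol with Ag2CO3 on Celite in hot toluene comes back to the route at lactone 21, which is opened with MeOH/Et3N as in step 14.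

Step 7. The activated β-hydroxy ketone may eliminate to the enone, which then closes by unselective oxa-Michael addition and scrambles C2 and C3. The fallback builds ring B by asymmetric conjugate addition and sets out from 8, lithiated to 9 as in step 5. Acylation of 9 with the Weinreb amide of tiglic acid F2 (made from tiglic acid, carbonyldiimidazole and MeNHOMe·HCl) should give the tris-MOM aryl tigloyl ketone F3. HCl in MeOH should then give the trihydroxyphenyl tigloyl ketone F4. Quinidine-catalysed intramolecular oxa-Michael addition in chlorobenzene should give the cis-chromanone F5 with the 2S centre set by the alkaloid. Equilibration at C3 with Et3N to the more stable trans isomer comes back to the route at 12.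

Step 5. The hindered, doubly ortho-substituted aryllithium may deprotonate the α-branched amide instead of adding to it. The fallback replaces acylation by aldehyde addition and oxidation and sets out from 6. Reduction with i-Bu2AlH (THF, −78 °C) should give the silyloxy aldehyde F6. Addition of 9 at −78 °C should give the benzylic carbinol F7 as a mixture at the new carbinol carbon, which is of no consequence. Oxidation with Dess–Martin periodinane (NaHCO3, CH2Cl2) comes back to the route at 10.

**Further compounds**

F1 | step 14 | lactol: 2-hydroxy analogue of lactone 21 (C8-alkylated hemiacetal, both anomers) | CCC[C@H](CC(O)O1)c2c1c(CC=C(C)C)c(O)c1c2O[C@@H](C)[C@H](C)C1=O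
F2 | step 7 | (E)-N-methoxy-N,2-dimethylbut-2-enamide | C/C=C(\C)C(=O)N(C)OC
F3 | step 7 | (E)-2-methyl-1-[2,4,6-tris(methoxymethoxy)phenyl]but-2-en-1-one | C/C=C(\C)C(=O)c1c(OCOC)cc(OCOC)cc1OCOC
F4 | step 7 | (E)-2-methyl-1-(2,4,6-trihydroxyphenyl)but-2-en-1-one | C/C=C(\C)C(=O)c1c(O)cc(O)cc1O
F5 | step 7 | (2S,3R)-5,7-dihydroxy-2,3-dimethylchroman-4-one (cis) | Oc1cc(O)c2c(c1)O[C@@H](C)[C@@H](C)C2=O
F6 | step 5 | (2S,3R)-3-[(tert-butyldimethylsilyl)oxy]-2-methylbutanal | C[C@@H](O[Si](C)(C)C(C)(C)C)[C@H](C)C=O
F7 | step 5 | 3-[(tert-butyldimethylsilyl)oxy]-2-methyl-1-[2,4,6-tris(methoxymethoxy)phenyl]butan-1-ol (chain centres as in 10, both carbinol epimers) | C[C@@H](O[Si](C)(C)C(C)(C)C)[C@H](C)C(O)c1c(OCOC)cc(OCOC)cc1OCOC
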